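**Retrosynthetic overview**

1. The target is traced back to a tetracyclic spiro-γ-lactam by silyl ether cleavage, butenolide hydrogenation and a reductive vinylogous Mannich reaction. The α-methylbutyrolactone arrives as an intact, purchased furanone ring joined to C-5 of the pyrrolidine, so no ring is closed after the key step.
2. Key disconnection: the N–C(spiro) bond of the pyrrolidine and the bond between the cyclopentane CH and the first azepane CH2 are made in one amidyl-radical 5-exo / 7-endo cascade from a secondary amide that carries a vinyl sulfone on nitrogen.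
3. Enabling feature: the aza-quaternary carbon is common to cyclopentane, pyrrolidine and azepane, and its nitrogen is cis to the azepane CH2 on the neighbouring cyclopentane CH (the bond shared by cyclopentane and azepane). N and C can therefore be added across one cyclopentene C=C from the convex face of the lactone-fused ring.
4. The cyclopentene–lactone acid comes from (1R,5S)-2-oxabicyclo[3.3.0]oct-6-en-3-one: lactone enolate hydroxylation then methylation (tertiary carbinol), allylic oxidation, ethyl addition, oxidative transposition, conjugate reduction with triflation (endo ethyl), and Negishi coupling.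
5. Ring order: γ-lactone and cyclopentane are bought fused; the furanone is bought and attached late as a unit; the pyrrolidinone and then the azepane form in the key step, the azepane last.

Key step: step 15

Remark: the (1R,5S) enantiomer of the bicyclic lactone, tert-butyl but-3-yn-1-ylcarbamate and 3-methylfuran-2(5H)-one are taken as commercial. Locants follow 2-oxabicyclo[3.3.0]octane numbering (C-1 O-bearing ring fusion, C-3 carbonyl, C-5 other ring fusion); exo means the convex face, cis to H-1 and H-5.

**Route**

Step 1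
Reactants: 1 (1R,5S)-2-oxabicyclo[3.3.0]oct-6-en-3-one
Product: 3 4-exo-hydroxy-2-oxabicyclo[3.3.0]oct-6-en-3-one, via potassium enolate 2 (not isolated)
Conditions: KHMDS, THF, −78 °C; then 2-(phenylsulfonyl)-3-phenyloxaziridine; aq NH4Cl
Reagents that add atoms: 2-(phenylsulfonyl)-3-phenyloxaziridine, O=S(=O)(c1ccccc1)N1OC1c1ccccc1
Why: N-sulfonyloxaziridine oxidation of the lactone enolate (Davis oxidation) should deliver oxygen on the convex face to give the exo alcohol, and the configuration at C-4 is renewed in step 3 in any case.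

Step 2
Reactants: 3 4-exo-hydroxy-2-oxabicyclo[3.3.0]oct-6-en-3-one
Product: 4 4-exo-(tert-butyldimethylsilyloxy)-2-oxabicyclo[3.3.0]oct-6-en-3-one
Conditions: TBSCl, imidazole, DMF, rt
Reagents that add atoms: tert-butyldimethylsilyl chloride, CC(C)(C)[Si](C)(C)Cl
Why: Standard silylation of a secondary alcohol, needed so that C-4 can be enolised once more.

Step 3
Reactants: 4 4-exo-(tert-butyldimethylsilyloxy)-2-oxabicyclo[3.3.0]oct-6-en-3-one
Product: 6 4-exo-methyl-4-endo-(tert-butyldimethylsilyloxy)-2-oxabicyclo[3.3.0]oct-6-en-3-one, via lithium enolate 5 (not isolated)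
Conditions: LDA, THF, −78 °C; then MeI, DMPU, −78 → −40 °C
Reagents that add atoms: iodomethane, CI
Why: Enolate alkylation of the α-silyloxy lactone: methyl iodide should enter from the convex face, anti to the cyclopentene ring at C-5, so methyl ends exo and the silyloxy group endo, which is the configuration of the tertiary carbinol carbon of the target.

Step 4
Reactants: 6 4-exo-methyl-4-endo-(tert-butyldimethylsilyloxy)-2-oxabicyclo[3.3.0]oct-6-en-3-one
Product: 7 8-exo-hydroxy derivative of 6 (allylic alcohol at C-8, alkene still C-6=C-7)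
Conditions: SeO2 (30 mol %), t-BuOOH, CH2Cl2, rt
Reagents that add atoms: tert-butyl hydroperoxide, CC(C)(C)OO (oxygen atom, relayed by catalytic SeO2, O=[Se]=O)
Why: Catalytic SeO2 allylic hydroxylation (ene reaction then 2,3-sigmatropic shift) should occur at the only allylic methylene, C-8, because abstraction of the ring-fusion hydrogen at C-5 would need a strained ring-fusion alkene; the new carbinol centre (exo OH expected) is removed in step 5.

Step 5
Reactants: 7 8-exo-hydroxy allylic alcohol
Product: 8 4-exo-methyl-4-endo-(tert-butyldimethylsilyloxy)-2-oxabicyclo[3.3.0]oct-6-ene-3,8-dione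
Conditions: IBX, EtOAc, 75 °C
Reagents that add atoms: none
Why: IBX oxidation of a secondary allylic alcohol to the cyclopentenone.

Step 6
Reactants: 8 oct-6-ene-3,8-dione
Product: 9 8-exo-ethyl-8-endo-hydroxy tertiary allylic alcohol (C-6=C-7 retained)
Conditions: EtMgBr, LaCl3·2LiCl (30 mol %), THF, −78 °C; aq NH4Cl
Reagents that add atoms: ethylmagnesium bromide, CC[Mg]Br
Why: Lanthanum-assisted Grignard 1,2-addition to the enone carbonyl, which is far more electrophilic than the hindered α-quaternary lactone; ethyl should enter from the convex face, but this centre is made planar again in step 7.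

Step 7
Reactants: 9 tertiary allylic alcohol
Product: 10 8-ethyl-4-exo-methyl-4-endo-(tert-butyldimethylsilyloxy)-2-oxabicyclo[3.3.0]oct-7-ene-3,6-dione
Conditions: IBX, DMSO, 55 °C
Reagents that add atoms: none
Why: IBX-mediated oxidative 1,3-transposition of a tertiary allylic alcohol (Babler–Dauben type), which moves oxygen to C-6 and leaves ethyl on the β-carbon of the new enone.

Step 8
Reactants: 10 β-ethyl enone
Product: 12 8-endo-ethyl-4-exo-methyl-3-oxo-4-endo-(tert-butyldimethylsilyloxy)-2-oxabicyclo[3.3.0]oct-6-en-6-yl triflate, via dimethylphenylsilyl enol ether 11 (not isolated)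
Conditions: [(Ph3P)CuH]6 (5 mol %), PhMe2SiH, toluene, rt; then CsF, PhNTf2, DME, rt; aq NH4Cl
Reagents that add atoms: N-phenylbis(trifluoromethanesulfonimide), O=S(=O)(N(c1ccccc1)S(=O)(=O)C(F)(F)F)C(F)(F)F
Why: Copper hydride conjugate hydrosilylation should deliver hydride to C-8 from the convex face (ethyl endo, cis to the lactone oxygen as in the target) and fix the enolate as the C-6/C-7 silyl enol ether, which fluoride turns into the enol triflate without enolisation toward the ring-fusion carbon.

Step 9
Reactants: 12 enol triflate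
Product: 13 tert-butyl 3-[8-endo-ethyl-4-exo-methyl-3-oxo-4-endo-(tert-butyldimethylsilyloxy)-2-oxabicyclo[3.3.0]oct-6-en-6-yl]propanoate
Conditions: BrZnCH2CH2CO2t-Bu, Pd(PPh3)4 (5 mol %), THF, 50 °C
Reagents that add atoms: (3-tert-butoxy-3-oxopropyl)zinc bromide, CC(C)(C)OC(=O)CC[Zn]Br
Why: Negishi sp2–sp3 cross-coupling: oxidative addition of zerovalent palladium into the enol triflate, transmetallation with the ester-bearing alkylzinc and reductive elimination.

Step 10
Reactants: 13 tert-butyl ester
Product: 14 3-[8-endo-ethyl-4-exo-methyl-3-oxo-4-endo-(tert-butyldimethylsilyloxy)-2-oxabicyclo[3.3.0]oct-6-en-6-yl]propanoic acid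
Conditions: TMSOTf, 2,6-lutidine, CH2Cl2, 0 °C; then H2O
Reagents that add atoms: none
Why: Silyl triflate cleavage of the tert-butyl ester under buffered, non-protic conditions (loss of isobutene), chosen because a strong protic acid could lactonise the γ,δ-unsaturated acid onto the trisubstituted alkene.

Step 11
Reactants: 15 tert-butyl but-3-yn-1-ylcarbamate
Product: 16 tert-butyl [3-(phenylthio)but-3-en-1-yl]carbamate
Conditions: PhSH, Pd(OAc)2 (2 mol %), THF, 45 °C
Reagents that add atoms: thiophenol, Sc1ccccc1
Why: Pd(OAc)2-catalysed Markovnikov hydrothiolation of a terminal alkyne should give the 1,1-disubstituted vinyl sulfide.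

Step 12
Reactants: 16 vinyl sulfide
Product: 17 tert-butyl [3-(phenylsulfonyl)but-3-en-1-yl]carbamate
Conditions: mCPBA (2.2 equiv), CH2Cl2, 0 °C → rt
Reagents that add atoms: 3-chloroperoxybenzoic acid, O=C(OO)c1cccc(Cl)c1
Why: Peracid oxidation of sulfide to sulfone; the electron-poor vinyl sulfone formed is inert to the peracid.

Step 13
Reactants: 17 Boc-protected vinyl sulfone
Product: 18 3-(phenylsulfonyl)but-3-en-1-amine hydrochloride
Conditions: HCl (4 M in dioxane), rt
Reagents that add atoms: hydrogen chloride, Cl
Why: Acidolytic Boc cleavage; the amine is kept as its hydrochloride so that it cannot add to its own vinyl sulfone.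

Step 14
Reactants: 14 propanoic acid; 18 3-(phenylsulfonyl)but-3-en-1-amine hydrochloride
Product: 20 N-[3-(phenylsulfonyl)but-3-en-1-yl]amide of acid 14, via isobutyl carbonic anhydride 19 (not isolated)
Conditions: i-BuOCOCl, N-methylmorpholine, THF, −15 °C; then 18, N-methylmorpholine, −15 → 0 °C
Reagents that add atoms: none
Why: Mixed-anhydride amide formation; the amine is set free only in the presence of the activated acid at low temperature, where N-acylation should outrun aza-Michael addition.

Step 15
Reactants: 20 secondary amide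
Product: 21 tetracyclic sulfone lactam (spiro-pyrrolidin-2-one with N on the convex face; azepane cis-fused to the cyclopentane; PhSO2 on the azepane carbon β to the ring-fusion CH, both epimers)
Conditions: [Ir(dF(CF3)ppy)2(5,5'-d(CF3)bpy)]PF6 (2 mol %), NBu4[(BuO)2PO2] (25 mol %), PhCF3 (0.01 M), blue LEDs, rt, degassed
Reagents that add atoms: none
Why: Proton-coupled electron transfer from the amide N–H to the photoexcited iridium complex and the phosphate base gives an electrophilic amidyl radical, which closes the pyrrolidinone 5-exo-trig onto the electron-rich cyclopentene carbon bearing the tether (creating the aza-quaternary centre); the resulting nucleophilic secondary cyclopentyl radical then closes the azepane 7-endo-trig onto the CH2 terminus of the N-tethered vinyl sulfone, and the electrophilic α-sulfonyl radical is reduced by the divalent iridium complex and protonated, so the process is redox-neutral and has no stoichiometric hydrogen donor that could intercept the intermediate radical. The closest known reaction types are photocatalytic amidyl-radical alkene carboamination and tin-mediated amidyl 5-exo/6-endo polycyclisation. The aza-quaternary configuration should be set by attack of nitrogen on the convex face of the cis-fused bicyclic lactone, anti to the C(Me)(OTBS) substituent on the neighbouring ring-fusion carbon. The configuration of the CH shared by cyclopentane and azepane follows from the tether, which can only reach the face that carries nitrogen (cis fusion) and is anti to the endo ethyl group. The step needs 5-exo over 6-endo attack by nitrogen (polarity match and early transition state), terminal-carbon attack on the 1,1-disubstituted sulfonyl alkene (7-endo over 6-exo, secured by the sulfone) and cyclisation faster than 1,5-hydrogen transfer from the allylic CH2; the epimeric sulfone carbon is of no consequence because the sulfone is removed in step 16.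

Step 16
Reactants: 21 tetracyclic sulfone lactam
Product: 22 tetracyclic lactam (γ-lactone-fused cyclopentane, spiro-pyrrolidin-2-one, cis-fused azepane)
Conditions: 6% Na(Hg), Na2HPO4, THF/MeOH, −20 °C
Reagents that add atoms: none
Why: Reductive desulfonylation with sodium amalgam (electron-transfer cleavage of the C–S bond, then protonation) removes the activating group; lactone, lactam and silyl ether should survive the buffered conditions.

Step 17
Reactants: 23 3-methylfuran-2(5H)-one
Product: 24 3-methyl-2-(triisopropylsilyloxy)furan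
Conditions: TIPSOTf, Et3N, CH2Cl2, 0 °C
Reagents that add atoms: triisopropylsilyl triflate, CC(C)[Si](C(C)C)(C(C)C)OS(=O)(=O)C(F)(F)F
Why: Soft enolisation and O-silylation of the butenolide give the aromatic 2-silyloxyfuran.

Step 18
Reactants: 22 tetracyclic lactam; 24 3-methyl-2-(triisopropylsilyloxy)furan
Product: 26 butenolide Mannich adduct (4-methyl-5-oxo-2,5-dihydrofuran-2-yl group on the former lactam carbon), via N,O-silyl hemiaminal 25 (not isolated)
Conditions: IrCl(CO)(PPh3)2 (1 mol %), (Me2HSi)2O, toluene, rt; then 24, TMSOTf (10 mol %), CH2Cl2, −78 → 0 °C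
Reagents that add atoms: none
Why: Iridium-catalysed hydrosilylation reduces the tertiary lactam chemoselectively (lactones are untouched) to the N,O-silyl hemiaminal, which ionises to the pyrrolidinium ion and undergoes a vinylogous Mukaiyama–Mannich reaction at the furan γ-carbon; the nucleophile should approach anti to the lactone-bearing cyclopentane carbon of the spiro centre (cis to the azepane CH), and the usual open transition state should give the threo relationship at the butenolide carbon.

Step 19
Reactants: 26 butenolide Mannich adduct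
Product: 27 tert-butyldimethylsilyl ether of the target
Conditions: H2 (1 atm), Pd/C, EtOAc, rt
Reagents that add atoms: none
Why: Heterogeneous hydrogenation of the butenolide from the face opposite to its γ-substituent should give the cis-α-methyl-γ-substituted lactone.

Step 20
Reactants: 27 silyl ether of the target
Product: 28 CNP0260919.3 (target)
Conditions: HF·pyridine, THF, 0 °C → rt; aq NaHCO3
Reagents that add atoms: none
Why: Fluoride cleavage of the tertiary silyl ether should free the tertiary alcohol without touching the two lactones.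

**Compound list**

1 | (1R,5S)-2-oxabicyclo[3.3.0]oct-6-en-3-one | C1[C@H]2OC(=O)C[C@H]2C=C1 | starting material
2 | potassium enolate of 1 | C1[C@H]2OC([O-])=C[C@H]2C=C1.[K+] | intermediate
3 | 4-exo-hydroxy-2-oxabicyclo[3.3.0]oct-6-en-3-one | C1[C@H]2OC(=O)[C@H](O)[C@H]2C=C1 | intermediate
4 | 4-exo-(tert-butyldimethylsilyloxy)-2-oxabicyclo[3.3.0]oct-6-en-3-one | C1[C@H]2OC(=O)[C@H](O[Si](C)(C)C(C)(C)C)[C@H]2C=C1 | intermediate
5 | lithium enolate of 4 | C1[C@H]2OC([O-])=C(O[Si](C)(C)C(C)(C)C)[C@H]2C=C1.[Li+] | intermediate
6 | 4-exo-methyl-4-endo-(tert-butyldimethylsilyloxy)-2-oxabicyclo[3.3.0]oct-6-en-3-one | C1[C@H]2OC(=O)[C@@](C)(O[Si](C)(C)C(C)(C)C)[C@H]2C=C1 | intermediate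
7 | 8-exo-hydroxy-4-exo-methyl-4-endo-(tert-butyldimethylsilyloxy)-2-oxabicyclo[3.3.0]oct-6-en-3-one | O[C@@H]1[C@H]2OC(=O)[C@@](C)(O[Si](C)(C)C(C)(C)C)[C@H]2C=C1 | intermediate
8 | 4-exo-methyl-4-endo-(tert-butyldimethylsilyloxy)-2-oxabicyclo[3.3.0]oct-6-ene-3,8-dione | O=C1[C@H]2OC(=O)[C@@](C)(O[Si](C)(C)C(C)(C)C)[C@H]2C=C1 | intermediate
9 | 8-exo-ethyl-8-endo-hydroxy-4-exo-methyl-4-endo-(tert-butyldimethylsilyloxy)-2-oxabicyclo[3.3.0]oct-6-en-3-one | CC[C@]1(O)[C@H]2OC(=O)[C@@](C)(O[Si](C)(C)C(C)(C)C)[C@H]2C=C1 | intermediate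
10 | 8-ethyl-4-exo-methyl-4-endo-(tert-butyldimethylsilyloxy)-2-oxabicyclo[3.3.0]oct-7-ene-3,6-dione | CCC1=CC(=O)[C@H]2[C@@H]1OC(=O)[C@@]2(C)O[Si](C)(C)C(C)(C)C | intermediate
11 | C-6 dimethylphenylsilyl enol ether (C-6=C-7) of the 8-endo-ethyl ketone | CC[C@H]1[C@H]2OC(=O)[C@@](C)(O[Si](C)(C)C(C)(C)C)[C@H]2C(O[Si](C)(C)c2ccccc2)=C1 | intermediate
12 | 8-endo-ethyl-4-exo-methyl-3-oxo-4-endo-(tert-butyldimethylsilyloxy)-2-oxabicyclo[3.3.0]oct-6-en-6-yl triflate | CC[C@H]1[C@H]2OC(=O)[C@@](C)(O[Si](C)(C)C(C)(C)C)[C@H]2C(OS(=O)(=O)C(F)(F)F)=C1 | intermediate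
13 | tert-butyl 3-[8-endo-ethyl-4-exo-methyl-3-oxo-4-endo-(tert-butyldimethylsilyloxy)-2-oxabicyclo[3.3.0]oct-6-en-6-yl]propanoate | CC[C@H]1[C@H]2OC(=O)[C@@](C)(O[Si](C)(C)C(C)(C)C)[C@H]2C(CCC(=O)OC(C)(C)C)=C1 | intermediate
14 | 3-[8-endo-ethyl-4-exo-methyl-3-oxo-4-endo-(tert-butyldimethylsilyloxy)-2-oxabicyclo[3.3.0]oct-6-en-6-yl]propanoic acid | CC[C@H]1[C@H]2OC(=O)[C@@](C)(O[Si](C)(C)C(C)(C)C)[C@H]2C(CCC(=O)O)=C1 | intermediate
15 | tert-butyl but-3-yn-1-ylcarbamate | C#CCCNC(=O)OC(C)(C)C | starting material
16 | tert-butyl [3-(phenylthio)but-3-en-1-yl]carbamate | C=C(CCNC(=O)OC(C)(C)C)Sc1ccccc1 | intermediate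
17 | tert-butyl [3-(phenylsulfonyl)but-3-en-1-yl]carbamate | C=C(CCNC(=O)OC(C)(C)C)S(=O)(=O)c1ccccc1 | intermediate
18 | 3-(phenylsulfonyl)but-3-en-1-amine hydrochloride | C=C(CCN)S(=O)(=O)c1ccccc1.Cl | intermediate
19 | isobutyl carbonic anhydride of acid 14 | CC[C@H]1[C@H]2OC(=O)[C@@](C)(O[Si](C)(C)C(C)(C)C)[C@H]2C(CCC(=O)OC(=O)OCC(C)C)=C1 | intermediate
20 | N-[3-(phenylsulfonyl)but-3-en-1-yl]amide of acid 14 | CC[C@H]1[C@H]2OC(=O)[C@@](C)(O[Si](C)(C)C(C)(C)C)[C@H]2C(CCC(=O)NCCC(=C)S(=O)(=O)c2ccccc2)=C1 | intermediate
21 | tetracyclic sulfone lactam (spiro-pyrrolidin-2-one, cis-fused azepane bearing PhSO2, both sulfone epimers) | CC[C@H]1[C@H]2OC(=O)[C@@](C)(O[Si](C)(C)C(C)(C)C)[C@H]2[C@]23CCC(=O)N2CCC(S(=O)(=O)c2ccccc2)C[C@H]13 | intermediate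
22 | tetracyclic lactam (γ-lactone-fused cyclopentane, spiro-pyrrolidin-2-one, cis-fused azepane) | CC[C@H]1[C@H]2OC(=O)[C@@](C)(O[Si](C)(C)C(C)(C)C)[C@H]2[C@]23CCC(=O)N2CCCC[C@H]13 | intermediate
23 | 3-methylfuran-2(5H)-one | CC1=CCOC1=O | starting material
24 | 3-methyl-2-(triisopropylsilyloxy)furan | Cc1ccoc1O[Si](C(C)C)(C(C)C)C(C)C | intermediate
25 | N,O-silyl hemiaminal of 22 (lactam C=O reduced to CH–O–SiMe2–O–SiHMe2) | CC[C@H]1[C@H]2OC(=O)[C@@](C)(O[Si](C)(C)C(C)(C)C)[C@H]2[C@]23CCC(O[Si](C)(C)O[SiH](C)C)N2CCCC[C@H]13 | intermediate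
26 | butenolide Mannich adduct (threo, butenolide cis to the azepane CH across the pyrrolidine) | CC[C@H]1[C@H]2OC(=O)[C@@](C)(O[Si](C)(C)C(C)(C)C)[C@H]2[C@]23CC[C@@H]([C@@H]4C=C(C)C(=O)O4)N2CCCC[C@H]13 | intermediate
27 | tert-butyldimethylsilyl ether of the target | CC[C@H]1[C@H]2OC(=O)[C@@](C)(O[Si](C)(C)C(C)(C)C)[C@H]2[C@]23CC[C@@H]([C@@H]4C[C@H](C)C(=O)O4)N2CCCC[C@H]13 | intermediate
28 | CNP0260919.3 | CC[C@H]1[C@H]2OC(=O)[C@@](C)(O)[C@H]2[C@]23CC[C@@H]([C@@H]4C[C@H](C)C(=O)O4)N2CCCC[C@H]13 | target

**Step count and risks**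

Total step count: 20. Longest linear sequence: 16 steps (steps 1–10, 14–16, 18–20).

Steps most likely to fail:

Step 15 (key step). The cyclopentyl radical formed after the first ring closure may be lost by 1,5-hydrogen transfer from the allylic CH2 of the tether before it closes the seven-membered ring, or N–H activation of the N-alkyl amide may be too slow. Fallback: the route sets out from acid 14, which is converted through anhydride 19 with 2-chloroethylamine hydrochloride and N-methylmorpholine into the N-(2-chloroethyl) amide F1. The same photocatalytic amidyl cyclisation is then run with phenyl vinyl sulfone in excess as an intermolecular radical trap (known alkene carboamination), which should give the spiro-pyrrolidinone with a 2-(phenylsulfonyl)ethyl group cis to nitrogen F2. KHMDS in THF at −78 → 0 °C then forms the sulfonyl carbanion, which displaces chloride (7-exo-tet) and closes the azepane. The fallback comes back to the route at 21.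

Step 18. The furan may add to the wrong face of the pyrrolidinium ion, or threo/erythro control at the butenolide carbon may be poor.

Step 4. The ene step may take place at the ring-fusion C–H, or conversion may stop because the allylic position is deactivated by the neighbouring acyloxy group. Fallback: the route sets out from alkene 6, which undergoes a Schenck ene reaction with singlet oxygen (O2, tetraphenylporphyrin, hν, CH2Cl2) to the transposed allylic hydroperoxide F3. Ac2O, pyridine and DMAP (Kornblum–DeLaMare dehydration) give the unsubstituted enone F4. EtMgBr with CuBr·SMe2 (cat.) and TMSCl in THF at −78 °C gives the trimethylsilyl enol ether F5, and Pd(OAc)2 in MeCN (Saegusa–Ito oxidation) restores the enone with ethyl on the β-carbon. The fallback comes back at 10 and replaces steps 4–7.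

Further compounds
F1 | step 15 | N-(2-chloroethyl)amide of acid 14 | CC[C@H]1[C@H]2OC(=O)[C@@](C)(O[Si](C)(C)C(C)(C)C)[C@H]2C(CCC(=O)NCCCl)=C1
F2 | step 15 | spiro-pyrrolidin-2-one with N-(2-chloroethyl) and cis 2-(phenylsulfonyl)ethyl groups | CC[C@H]1[C@H]2OC(=O)[C@@](C)(O[Si](C)(C)C(C)(C)C)[C@H]2[C@@]2(CCC(=O)N2CCCl)[C@@H]1CCS(=O)(=O)c1ccccc1
F3 | step 4 | 6-exo-hydroperoxy-4-exo-methyl-4-endo-(tert-butyldimethylsilyloxy)-2-oxabicyclo[3.3.0]oct-7-en-3-one | C1=C[C@@H](OO)[C@H]2[C@@H]1OC(=O)[C@@]2(C)O[Si](C)(C)C(C)(C)C
F4 | step 4 | 4-exo-methyl-4-endo-(tert-butyldimethylsilyloxy)-2-oxabicyclo[3.3.0]oct-7-ene-3,6-dione | C1=CC(=O)[C@H]2[C@@H]1OC(=O)[C@@]2(C)O[Si](C)(C)C(C)(C)C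
F5 | step 4 | C-6 trimethylsilyl enol ether (C-6=C-7) of the 8-exo-ethyl ketone | CC[C@@H]1[C@H]2OC(=O)[C@@](C)(O[Si](C)(C)C(C)(C)C)[C@H]2C(O[Si](C)(C)C)=C1
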